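## Retrosynthetic overview

1. Burkinabin C ⇐ hydrogenolysis of tetrabenzyl precursor 16 ⇐ double esterification of benzyl 3-O-benzylquinate 14 with O-benzylvanillic acid 15 (both esters placed at once on the trans-4,5-diol).
2. 14 ⇐ 3-O-benzyl-1,5-quinide 13 (lactone opening to the benzyl ester) ⇐ quinide 12 (alkylation of the equatorial O3) ⇐ quinide acetonide 11.
3. Key disconnection: the cyclohexane bond C1–C2 and the lactone of 11 ⇐ seven-membered 1,2-dione 8, by transannular hemiketalisation and benzilic ester 1,2-shift (7 → 6 ring contraction). Enabling feature: the C1/C2 1,2-dicarbonyl of the cycloheptane with the C6 oxygen γ to C2, able to bridge as an oxolane hemiketal (8-oxabicyclo[3.2.1]octane), while the cis C4/C5 diol is locked in a dioxolane.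
4. 8 ⇐ cycloheptene 6 (dihydroxylation, oxidation) ⇐ ring-closing metathesis of 1,8-diene 5 ⇐ catalyst-controlled C-allylation of alcohol 3 ⇐ Wittig methylenation of 2-deoxy-L-ribose acetonide 2.
5. Ring order: dioxolane (step 1) → cycloheptene (step 5) → bridged oxolane hemiketal, then cyclohexane and γ-lactone (all in step 8) → dioxolane and lactone opened (steps 9 and 11).

Key step: step 8

Remark: the SMILES is read as 4,5-di-O-vanilloyl-(−)-quinic acid (O3 free and cis to O4, carboxyl cis to O5); cycloheptane intermediates are numbered C1/C2 (alkene, later dione carbons), C3/C7 (CH2), C4/C5 (acetonide), C6 (silyloxy), so that C1, C4, C5, C6 become C1, C3, C4, C5 of the quinic core and C2 becomes the carboxyl carbon.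

## Route

Step 1
Reactants: 1 2-deoxy-L-ribose
Product: 2 2-deoxy-3,4-O-isopropylidene-L-erythro-pentopyranose
Conditions: 2-methoxypropene, PPTS (cat.), EtOAc, 0 °C → rt
Reagents that add atoms: 2-methoxypropene (C=C(C)OC)
Why: Acid-catalysed kinetic acetonide formation takes the cis-3,4-diol of the pyranose form and leaves the anomeric hydroxyl free, so the two sugar stereocentres (later C3 and C4 of the quinic core) are carried on unchanged.

Step 2
Reactants: 2 2-deoxy-3,4-O-isopropylidene-L-erythro-pentopyranose
Product: 3 [(4S,5R)-2,2-dimethyl-5-(prop-2-en-1-yl)-1,3-dioxolan-4-yl]methanol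
Conditions: Ph3PCH3Br, KOtBu (excess), THF, 0 °C → reflux
Reagents that add atoms: methyltriphenylphosphonium bromide (C[P+](c1ccccc1)(c1ccccc1)c1ccccc1.[Br-])
Why: Wittig methylenation of the lactol through its open-chain aldehyde should give the terminal alkene and free the primary hydroxyl without touching the stereocentres.

Step 3
Reactants: 3 [(4S,5R)-2,2-dimethyl-5-(prop-2-en-1-yl)-1,3-dioxolan-4-yl]methanol
Product: 4 (1R)-1-[(4S,5R)-2,2-dimethyl-5-(prop-2-en-1-yl)-1,3-dioxolan-4-yl]but-3-en-1-ol
Conditions: [Ir(cod)Cl]2 (cat.), (R)-BINAP (cat.), 4-chloro-3-nitrobenzoic acid (cat.), Cs2CO3 (cat.), allyl acetate, THF, 100 °C (sealed tube)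
Reagents that add atoms: allyl acetate (C=CCOC(C)=O)
Why: Iridium-catalysed transfer-hydrogenative carbonyl allylation from the alcohol oxidation level dehydrogenates the primary alcohol and traps the transient, epimerisable α-alkoxy aldehyde with the chiral π-allyliridium C,O-benzoate, whose ligand (the antipode that attacks the Re face) should set the new carbinol as (R), i.e. 1,2-syn to the dioxolane oxygen and against the intrinsic anti preference of the substrate.

Step 4
Reactants: 4 (1R)-1-[(4S,5R)-2,2-dimethyl-5-(prop-2-en-1-yl)-1,3-dioxolan-4-yl]but-3-en-1-ol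
Product: 5 O-triethylsilyl ether of 4
Conditions: Et3SiCl, imidazole, CH2Cl2, 0 °C → rt
Reagents that add atoms: chlorotriethylsilane (CC[Si](Cl)(CC)CC)
Why: Standard silylation of the secondary alcohol; the triethylsilyl group should survive metathesis, dihydroxylation and cold activated-DMSO oxidation and can later be removed with buffered fluoride without base.

Step 5
Reactants: 5 O-triethylsilyl ether of 4
Product: 6 cis-4,5-(isopropylidenedioxy)-6-(triethylsilyloxy)cyclohept-1-ene (C6–O trans to C5–O)
Conditions: (H2IMes)(PCy3)Cl2Ru=CHPh (3 mol%), CH2Cl2 (5 mM), 40 °C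
Reagents that add atoms: none
Why: Ring-closing metathesis of the 1,8-diene should close the seven-membered ring, helped by the cis-dioxolane that holds the two allyl chains gauche, and it creates no stereocentre.

Step 6
Reactants: 6 cis-4,5-(isopropylidenedioxy)-6-(triethylsilyloxy)cyclohept-1-ene
Product: 7 cis-1,2-diol of 6 (4,5-O-isopropylidene-6-O-triethylsilylcycloheptane-1,2,4,5,6-pentol)
Conditions: OsO4 (cat.), NMO, acetone/H2O, rt
Reagents that add atoms: osmium tetroxide (O=[Os](=O)(=O)=O); N-methylmorpholine N-oxide (C[N+]1([O-])CCOCC1); water (O)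
Why: Catalytic syn-dihydroxylation of the only alkene; which face is attacked does not matter because both new carbinol carbons become carbonyls in step 7.

Step 7
Reactants: 7 cis-1,2-diol of 6
Product: 8 4,5-(isopropylidenedioxy)-6-(triethylsilyloxy)cycloheptane-1,2-dione
Conditions: DMSO, (CF3CO)2O, CH2Cl2, −78 °C; Et3N, −78 → −30 °C; used crude
Reagents that add atoms: none
Why: Swern-type (activated DMSO) oxidation converts vicinal diols into 1,2-diones without C–C cleavage, and the low temperature and short contact with Et3N should limit enolisation and β-elimination of the C4 and C6 oxygens.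

Step 8
Reactants: 8 4,5-(isopropylidenedioxy)-6-(triethylsilyloxy)cycloheptane-1,2-dione
Product: 11 3,4-O-isopropylidene-1,5-quinide (quinide acetonide), via hydroxy dione 9 (not isolated), via bridged hemiketal 10 (not isolated)
Conditions: HF·pyridine, pyridine, THF, 0 °C → rt; then Et3N (excess), DBU, 0 °C → rt (one pot)
Reagents that add atoms: none
Why: Proposed new method: buffered fluoride frees the C6 hydroxyl, which adds across the ring to the C2 carbonyl to give the 8-oxabicyclo[3.2.1]octane hemiketal 10, and on deprotonation by DBU the hemiketal alkoxide reforms C=O at C2 while C3 migrates with its electron pair to the neighbouring C1 carbonyl, so that the cycloheptane becomes the cyclohexane and the hemiketal ring becomes the γ-lactone in one event. The closest known reactions are the hydroxide-induced benzilic acid ring contraction of cyclic 1,2-diones and the benzilic ester rearrangement with external alkoxides; new here is that the alkoxide is the substrate's own hydroxyl, delivered transannularly. Ring closures: the oxolane ring by 5-exo-trig hemiketalisation, the six-membered carbocycle by the 1,2-carbon shift of C3 from C2 to C1, and the lactone is the former hemiketal ring. The only new stereocentre, quaternary C1, is fixed by the tether, because the oxygen bridge from C6 forces the carboxyl carbon to be cis to the C6 oxygen and hence the tertiary hydroxyl cis to the C4/C5 oxygens, as in quinic acid; C4, C5 and C6 are not touched. The step needs site selectivity and must outrun β-elimination: the acetonide blocks O4 and O5, O6 could reach C1 only through a four-membered ring, and in 10 C2 is sp3 (no enolate towards the C4 oxygen) while the C6–O bond lies in the five-membered ring, poorly aligned with a C1/C7 enolate. The driving force is the conversion of an α-keto hemiketal into an ester and a tertiary alcohol.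

Step 9
Reactants: 11 3,4-O-isopropylidene-1,5-quinide
Product: 12 1,5-quinide (quinic acid γ-lactone)
Conditions: TFA/H2O (4:1), 0 °C → rt
Reagents that add atoms: none
Why: Aqueous acid hydrolyses the isopropylidene ketal while the γ-lactone, which itself forms from quinic acid under acid, should stay closed.

Step 10
Reactants: 12 1,5-quinide
Product: 13 3-O-benzyl-1,5-quinide
Conditions: Ph2B–OCH2CH2NH2 (10 mol%), BnBr, Ag2O, MeCN, 40 °C
Reagents that add atoms: benzyl bromide (BrCc1ccccc1)
Why: Borinic-acid-catalysed regioselective O-alkylation of a cis-1,2-diol, in which the diarylborinate binds O3/O4 and its equatorial oxygen (O3; O4 is axial in the locked lactone chair) is benzylated while the tertiary C1 hydroxyl is too hindered to compete.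

Step 11
Reactants: 13 3-O-benzyl-1,5-quinide
Product: 14 benzyl 3-O-benzylquinate
Conditions: LiOH·H2O, THF/H2O, 0 °C; evaporate; BnBr, DMF, rt
Reagents that add atoms: lithium hydroxide ([Li+].[OH-]); benzyl bromide (BrCc1ccccc1)
Why: Saponification of the γ-lactone followed by SN2 O-alkylation of the carboxylate in the same flask should give the benzyl ester and free the C5 hydroxyl without affecting any stereocentre.

Step 12
Reactants: 14 benzyl 3-O-benzylquinate; 15 4-(benzyloxy)-3-methoxybenzoic acid
Product: 16 benzyl 3-O-benzyl-4,5-bis-O-[4-(benzyloxy)-3-methoxybenzoyl]quinate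
Conditions: 15 (2.5 equiv), DCC, DMAP, CH2Cl2, 0 °C → rt
Reagents that add atoms: 4-(benzyloxy)-3-methoxybenzoic acid (COc1cc(ccc1OCc1ccccc1)C(=O)O)
Why: Steglich esterification acylates the two equatorial secondary hydroxyls at C4 and C5, while O3 is blocked as its benzyl ether and the tertiary C1 hydroxyl should not react, so the diester is regiochemically unambiguous.

Step 13
Reactants: 16 benzyl 3-O-benzyl-4,5-bis-O-[4-(benzyloxy)-3-methoxybenzoyl]quinate
Product: 17 Burkinabin C
Conditions: H2 (1 atm), Pd/C, EtOAc/MeOH, rt
Reagents that add atoms: none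
Why: Hydrogenolysis removes the benzyl ester, the C3 benzyl ether and both aryl benzyl ethers under neutral conditions, which avoids the base-promoted acyl migration typical of acylquinic acids.

## Compound list

1 | 2-deoxy-L-ribose (pyranose form, anomeric mixture) | OC1C[C@@H](O)[C@@H](O)CO1 | starting material
2 | 2-deoxy-3,4-O-isopropylidene-L-erythro-pentopyranose (anomeric mixture) | OC1C[C@H]2OC(C)(C)O[C@H]2CO1 | intermediate
3 | [(4S,5R)-2,2-dimethyl-5-(prop-2-en-1-yl)-1,3-dioxolan-4-yl]methanol | OC[C@@H]1OC(C)(C)O[C@@H]1CC=C | intermediate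
4 | (1R)-1-[(4S,5R)-2,2-dimethyl-5-(prop-2-en-1-yl)-1,3-dioxolan-4-yl]but-3-en-1-ol | C=CC[C@@H](O)[C@@H]1OC(C)(C)O[C@@H]1CC=C | intermediate
5 | O-triethylsilyl ether of 4 (stereocentres as in 4) | C=CC[C@@H](O[Si](CC)(CC)CC)[C@@H]1OC(C)(C)O[C@@H]1CC=C | intermediate
6 | cis-4,5-(isopropylidenedioxy)-6-(triethylsilyloxy)cyclohept-1-ene, C6–O trans to C5–O | C1=CC[C@H]2OC(C)(C)O[C@H]2[C@H](O[Si](CC)(CC)CC)C1 | intermediate
7 | cis-1,2-diol of 6 (configuration at C1/C2 not defined, both facial isomers converge) | OC1C(O)C[C@H]2OC(C)(C)O[C@H]2[C@H](O[Si](CC)(CC)CC)C1 | intermediate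
8 | 4,5-(isopropylidenedioxy)-6-(triethylsilyloxy)cycloheptane-1,2-dione (4,5-cis, 5,6-trans) | O=C1C(=O)C[C@H]2OC(C)(C)O[C@H]2[C@H](O[Si](CC)(CC)CC)C1 | intermediate
9 | 6-hydroxy-4,5-(isopropylidenedioxy)cycloheptane-1,2-dione | O=C1C(=O)C[C@H]2OC(C)(C)O[C@H]2[C@H](O)C1 | intermediate (not isolated)
10 | 5-hydroxy-2,3-(isopropylidenedioxy)-8-oxabicyclo[3.2.1]octan-6-one (bridged hemiketal) | O=C1C[C@H]2O[C@]1(O)C[C@H]1OC(C)(C)O[C@H]12 | intermediate (not isolated)
11 | 3,4-O-isopropylidene-1,5-quinide | O[C@@]1(C(=O)O2)C[C@H]3OC(C)(C)O[C@H]3[C@H]2C1 | intermediate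
12 | 1,5-quinide | O[C@@]1(C(=O)O2)C[C@@H](O)[C@@H](O)[C@H]2C1 | intermediate
13 | 3-O-benzyl-1,5-quinide | O[C@@]1(C(=O)O2)C[C@@H](OCc3ccccc3)[C@@H](O)[C@H]2C1 | intermediate
14 | benzyl 3-O-benzylquinate | O[C@@]1(C(=O)OCc2ccccc2)C[C@@H](OCc2ccccc2)[C@@H](O)[C@H](O)C1 | intermediate
15 | 4-(benzyloxy)-3-methoxybenzoic acid | COc1cc(ccc1OCc1ccccc1)C(=O)O | starting material
16 | benzyl 3-O-benzyl-4,5-bis-O-[4-(benzyloxy)-3-methoxybenzoyl]quinate | O[C@@]1(C(=O)OCc2ccccc2)C[C@@H](OCc2ccccc2)[C@@H](OC(=O)c2ccc(OCc3ccccc3)c(OC)c2)[C@H](OC(=O)c2ccc(OCc3ccccc3)c(OC)c2)C1 | intermediate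
17 | Burkinabin C (4,5-di-O-vanilloylquinic acid) | COc1cc(C(=O)O[C@@H]2[C@H](O)C[C@@](O)(C(=O)O)C[C@H]2OC(=O)c2ccc(O)c(OC)c2)ccc1O | target

## Summary

Total step count: 13. Longest linear sequence: 13 steps (1 → 17); acid 15 is purchased.

## Steps most likely to fail

Step 8 (key step, new method). The open hydroxy dione may lose the C6 or C4 oxygen by β-elimination or undergo retro-aldol cleavage before it hemiketalises, or the hemiketal may persist without undergoing the 1,2-shift. The fallback uses known chemistry and sets out from dione 8. The classical hydroxide-induced benzilic acid rearrangement (KOH or Ba(OH)2, aqueous dioxane, 0 °C → rt) should contract the ring without the tether. It would give the triethylsilyl ether of 3,4-O-isopropylidenequinic acid F1 together with its C1 epimer. Desilylation (HF·pyridine) would give 3,4-O-isopropylidenequinic acid F2. Acid-catalysed dehydrative lactonisation (TsOH, toluene, reflux), which only the isomer with carboxyl cis to O5 can undergo, comes back to the route at lactone 11. The epimeric acid is removed by bicarbonate extraction.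

Step 3. The catalyst-controlled addition works against the substrate's intrinsic anti preference, so facial selectivity may be poor; the terminal alkene may also isomerise at 100 °C. The fallback sets out from alcohol 3. Oxidation (TEMPO, PhI(OAc)2) would give (4R,5R)-2,2-dimethyl-5-(prop-2-en-1-yl)-1,3-dioxolane-4-carbaldehyde F3. Substrate-controlled anti allylation (allyl bromide, Zn, THF/aq. NH4Cl) would give the (1S)-epimer of 4, alcohol F4. Mitsunobu inversion (4-nitrobenzoic acid, PPh3, DIAD) would give the (1R)-4-nitrobenzoate F5, and methanolysis (K2CO3, MeOH) comes back to the route at 4.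

Step 7. Enolisation of the forming dione under Et3N may expel the β-oxygens, or the diol may be cleaved. The fallback sets out from cycloheptene 6 and avoids the diol and the amine base. RuO4-catalysed ketohydroxylation (RuCl3 cat., Oxone, NaHCO3, EtOAc/MeCN/H2O) would give the α-hydroxy ketone F6 (either regioisomer serves). Oxidation of the acyloin with Dess–Martin periodinane (NaHCO3, CH2Cl2) comes back to the route at dione 8.

## Further compounds

F1 | step 8 | triethylsilyl ether of 3,4-O-isopropylidenequinic acid (5-O-TES) | OC(=O)[C@]1(O)C[C@H]2OC(C)(C)O[C@H]2[C@H](O[Si](CC)(CC)CC)C1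
F2 | step 8 | 3,4-O-isopropylidenequinic acid | OC(=O)[C@]1(O)C[C@H]2OC(C)(C)O[C@H]2[C@H](O)C1
F3 | step 3 | (4R,5R)-2,2-dimethyl-5-(prop-2-en-1-yl)-1,3-dioxolane-4-carbaldehyde | O=C[C@@H]1OC(C)(C)O[C@@H]1CC=C
F4 | step 3 | (1S)-1-[(4S,5R)-2,2-dimethyl-5-(prop-2-en-1-yl)-1,3-dioxolan-4-yl]but-3-en-1-ol | C=CC[C@H](O)[C@@H]1OC(C)(C)O[C@@H]1CC=C
F5 | step 3 | 4-nitrobenzoate of 4 (1R) | C=CC[C@@H](OC(=O)c1ccc(cc1)[N+](=O)[O-])[C@@H]1OC(C)(C)O[C@@H]1CC=C
F6 | step 7 | 2-hydroxy-4,5-(isopropylidenedioxy)-6-(triethylsilyloxy)cycloheptan-1-one (carbinol configuration not defined) | O=C1C(O)C[C@H]2OC(C)(C)O[C@H]2[C@H](O[Si](CC)(CC)CC)C1
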